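The time of reading was 15 min, and by then a flask with these charges should long have stopped moving, so I wanted the level its curve runs into.

| setting | cedar | birch | grey | green | blue |
|---|---|---|---|---|---|
| starting material | 0.45 M | 0.45 M | 0.45 M | 0.45 M | 0.45 M |
| coupling partner | 0.225 M | 0.225 M | 0.225 M | 0.225 M | 0.225 M |
| scavenger | 0.16 M | 0.37 M | 0.140 M | 0.200 M | 0.300 M |
| remark | run made earlier | run made earlier |  |  |  |
| time |  |  | 15 min | 15 min | 15 min |

| run | time / min | starting material / % | target / % |
|---|---|---|---|
| cedar | 0.833 | 72 | 8 |
| cedar | 2.00 | 56 | 19 |
| cedar | 5.00 | 52 | 29 |
| cedar | 10.0 | 55 | 33 |
| birch | 2.50 | 55 | 26 |
| birch | 5.00 | 48 | 33 |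
| birch | 8.00 | 50 | 35 |
| birch | 10.0 | 51 | 31 |

(each reading ± 2 percentage points)



* part of the starting material that has reacted at the end, grey
* part of the starting material that has reacted at the end, green
* part of the starting material that has reacted at the end, blue
* what raising the concentration of scavenger from its lowest to its highest value here does to the part of the starting material that has reacted (changes below 5 percentage points count as none) (no change / it falls / it rises)

I reckoned with one quantity, the partner ceiling: the charge of coupling partner divided by the charge of starting material, 50.0%, which is the most starting material that can react if each coupling partner takes one. That makes the coupling partner the limiting reagent. Then I drew the curve. In the cedar run, 28.0% had reacted at 0.833 min, one scattered reading, which gives a mean slope up to that time of 0.336 /min, a chord and not the slope at the very start. A straight line at that mean slope meets the ceiling at a rough knee of 1.49 min, which comes earlier than the reading, so I took 15 min to lie on the level.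

What remained was a small correction to the ceiling. Averaged over the readings at 5.00 min and 10.0 min, the cedar run stood 3.5 percentage points below the ceiling and the birch run 0.5 points above it, with a scatter of 2 points on each reading. The two averages differed by 4 points, less than 5 points, across scavenger from 0.16 M to 0.37 M. So I put grey, green and blue between 46.5% and 50.0%, with no change.

The forecast gave 45%, 46% and 48%, and no change, saying “Consumption is therefore set by the partner, not the scavenger”. Its grey value stands slightly below my range.

Grey, green and blue gave 50.0%, 50.0% and 50.0%, a change of 0 points: no change.

    starting material + coupling partner → intermediate + released group (k = 0.0720 /M/s)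
    intermediate → target (k = 0.0140 /s)
    scavenger + released group → scavenged by-product (k = 0.170 /M/s)
    intermediate → side product (k = 0.00770 /s)
    coupling partner + released group ⇌ idle adduct, settled at all times (K = 6.10 /M)

Green stood on the ceiling, with 0% of its coupling partner left against 50% of its starting material. Its answer moved by 5 points with coupling partner down at 0.203 M or up at 0.248 M; the upward move is the one that carries it away from the forecast's 46%, which already stood below green's result. The neighbouring flask is grey with 0.090 M of coupling partner. Its ceiling is 20.0%, and it gave 20.0%, with 0% of its coupling partner and 36% of its scavenger left.

The numbers in the tables were computed on assumed constants; the scatter is artificial.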